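**Retrosynthetic overview**

1. Feature: rings A and C are each a C6O3 unit isomeric with a 3-aryl-4-hydroxy-6-methyl-2-pyranone (arene C1, C2, C3, C4, C5, C6 = pyranone C3, C4, C5, C6, 6-CH3, C2). Of the two oxygens flanking the axis carbon C1, O-2 is the free enolic 4-OH of the pyranone and O-6 is hidden in the lactone carbonyl. The later sulfate site can therefore be tagged before the arene exists.
2. End game: the S–O bonds at O-2 of rings A and C and seven O-benzyl bonds are cut last. The tag at O-2 is 4-methoxybenzyl (PMB) rather than allyl, because the ring transposition needs alkoxide at about 170 °C, where an allyl ether would undergo [3,3] shift and double-bond migration.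
3. Key disconnection: C5–C6 of ring A and of ring C at once, back to ring B carrying two 4-PMB-oxy-6-methyl-2-pyranon-3-yl groups.
4. The two ring B–pyranone C3 bonds come from two rhodium-carbenoid arylations of 1,3,5-tris(benzyloxy)benzene with 3-diazo-6-methylpyran-2,4-dione. Each is followed at once by O-tagging, so that no free enol meets the second carbenoid.
5. Ring order: ring B (phloroglucinol) and both pyranone rings are bought; rings A and C are formed together in step 8.

Key step: step 8

Remark: the target carries no descriptor at its two biaryl axes, so all bis-pyranones and terphenyls are carried as rotamer mixtures without control. The target is drawn as the bis(hydrogen sulfate), which is released from its disodium salt (the storage form) only in the last operation.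

**Step 1**
Reactants: 1 phloroglucinol
Product: 2 1,3,5-triacetoxybenzene
Conditions: Ac2O, pyridine, rt
Reagents that add atoms: acetic anhydride, CC(=O)OC(C)=O
Why: Pyridine-promoted O-acetylation (nucleophilic acyl substitution) caps all three phenols and provides the substrate for a benzylation that never exposes the free phloroglucinol polyanion.

**Step 2**
Reactants: 2 1,3,5-triacetoxybenzene; 3 benzyl chloride
Product: 4 1,3,5-tris(benzyloxy)benzene
Conditions: NaH, BnCl, DMF, 0 °C; H2O (3 equiv) added slowly; rt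
Reagents that add atoms: benzyl chloride, ClCc1ccccc1
Why: This is a Williamson ether synthesis with in situ deacetylation, in which NaOH made from NaH and water frees one phenoxide at a time and each is O-benzylated before the ambident polyanion responsible for C-benzylation of phloroglucinol can build up.

**Step 3**
Reactants: 5 4-hydroxy-6-methyl-2H-pyran-2-one
Product: 6 3-diazo-6-methyl-2H-pyran-2,4(3H)-dione
Conditions: 4-acetamidobenzenesulfonyl azide, Et3N, MeCN, 0 °C to rt
Reagents that add atoms: 4-acetamidobenzenesulfonyl azide, CC(=O)Nc1ccc(cc1)S(=O)(=O)N=[N+]=[N-]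
Why: Regitz diazo transfer takes place at C3, the only doubly activated carbon of the cyclic beta-keto lactone.

**Step 4**
Reactants: 4 1,3,5-tris(benzyloxy)benzene (excess, recovered); 6 3-diazo-6-methyl-2H-pyran-2,4(3H)-dione
Product: 7 4-hydroxy-6-methyl-3-[2,4,6-tris(benzyloxy)phenyl]-2H-pyran-2-one
Conditions: Rh2(OAc)4 (2 mol %), PhF, reflux, slow addition of 6
Reagents that add atoms: none
Why: This is a formal aromatic C–H insertion of a rhodium carbenoid (electrophilic attack on the trialkoxyarene, proton shift, enolisation), a known arylation of cyclic 2-diazo-1,3-dicarbonyl compounds with electron-rich arenes, in which the three ring-B C–H sites are equivalent and excess arene holds back a second arylation and O–H insertion into the product enol.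

**Step 5**
Reactants: 7 4-hydroxy-6-methyl-3-[2,4,6-tris(benzyloxy)phenyl]-2H-pyran-2-one; 8 4-methoxybenzyl chloride
Product: 9 4-[(4-methoxybenzyl)oxy]-6-methyl-3-[2,4,6-tris(benzyloxy)phenyl]-2H-pyran-2-one
Conditions: 4-MeOC6H4CH2Cl, K2CO3, Bu4NI (cat.), DMF, 50 °C
Reagents that add atoms: 4-methoxybenzyl chloride, COc1ccc(CCl)cc1
Why: Williamson-type O-alkylation of the vinylogous acid goes to O-4 because C3 is blocked by the bulky aryl group, and it both places the tag and removes the acidic enol before the next carbenoid step.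

**Step 6**
Reactants: 9 4-[(4-methoxybenzyl)oxy]-6-methyl-3-[2,4,6-tris(benzyloxy)phenyl]-2H-pyran-2-one; 6 3-diazo-6-methyl-2H-pyran-2,4(3H)-dione (excess)
Product: 10 1,3,5-tris(benzyloxy)-2-(4-hydroxy-6-methyl-2-oxo-2H-pyran-3-yl)-4-{4-[(4-methoxybenzyl)oxy]-6-methyl-2-oxo-2H-pyran-3-yl}benzene
Conditions: Rh2(OAc)4 (3 mol %), PhF, reflux, 6 by syringe pump
Reagents that add atoms: none
Why: The same rhodium-carbenoid aromatic C–H insertion applies; the two remaining ring-B C–H sites are equivalent, so only the 2,4-pattern can arise, and ring B with three alkoxy donors remains far more nucleophilic than the anisyl ring of the tag or the electron-poor pyranone diene.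

**Step 7**
Reactants: 10 the mono-tagged bis-pyranone; 8 4-methoxybenzyl chloride
Product: 11 1,3,5-tris(benzyloxy)-2,4-bis{4-[(4-methoxybenzyl)oxy]-6-methyl-2-oxo-2H-pyran-3-yl}benzene
Conditions: 4-MeOC6H4CH2Cl, K2CO3, Bu4NI (cat.), DMF, 50 °C
Reagents that add atoms: 4-methoxybenzyl chloride, COc1ccc(CCl)cc1
Why: Williamson-type O-alkylation of the second vinylogous acid proceeds as in step 5 and completes the doubly tagged precursor.

**Step 8**
Reactants: 11 1,3,5-tris(benzyloxy)-2,4-bis{4-[(4-methoxybenzyl)oxy]-6-methyl-2-oxo-2H-pyran-3-yl}benzene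
Product: 13 1,3,5-tris(benzyloxy)-2,4-bis{2,4-dihydroxy-6-[(4-methoxybenzyl)oxy]phenyl}benzene, via ring-opened bis(keto ester) 12 (not isolated)
Conditions: NaH (12 equiv), dry degassed 4-MeOC6H4CH2OH (solvent), Ar, about 170 °C; AcOH quench
Reagents that add atoms: 4-methoxybenzyl alcohol as its sodium alkoxide, COc1ccc(CO)cc1 (ester alkoxy groups of 12; no atom of it is needed in 13)
Why: Sodium 4-methoxybenzyl oxide adds to the lactone carbonyl C2 of each pyranone and the C6 enolate oxygen leaves, giving keto ester 12 with the new ester and the acetonyl chain held cis by the former C3=C4 ring bond; the minor methyl-side enolate then attacks that ester, alkoxide is expelled and the cyclohexenedione enolises to the resorcinol dianion. The closest known reaction type is the alkoxide-induced isomerisation of 4-methoxy-6-methyl-2-pyranone to phloroglucinol monomethyl ether in methanolic methoxide well above 150 °C, an intramolecular Claisen (Dieckmann-type) condensation, applied here twice to a 3-aryl member of the same class. Rings A and C each close in the 6-(enolendo)-exo-trig mode with formation of C5–C6 (former methyl carbon to former lactone carbon), and no stereocentre arises. Selectivity between the two enolisable carbons is needed and is secured by ring size: the more abundant methylene enolate could only close a four-membered ring and stays in equilibrium, while irreversible phenoxide formation drains the methyl pathway. Selectivity at oxygen is secured by matching tag, ester and solvent, so that addition–elimination at C4 and transesterification are degenerate, attack at C6 is reversible, and the aryl benzyl ethers of ring B have no exchange pathway; a benzyl group lost by SN2 attack would be put back in step 9. The PMB tag has neither a [3,3] pathway nor a double bond that base can move, which allows the temperature that the low share of reactive enolate and the flanking 2,6-bis(benzyloxy)aryl group call for.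

**Step 9**
Reactants: 13 the tetraphenol; 3 benzyl chloride
Product: 14 1,3,5-tris(benzyloxy)-2,4-bis{2,4-bis(benzyloxy)-6-[(4-methoxybenzyl)oxy]phenyl}benzene
Conditions: BnCl, K2CO3, Bu4NI (cat.), DMF, 60 °C
Reagents that add atoms: benzyl chloride, ClCc1ccccc1
Why: Williamson ether synthesis on 5-alkoxyresorcinol-type phenols, which O-alkylate far more cleanly than phloroglucinol itself, leaves the two PMB ethers as the only differentiated oxygens.

**Step 10**
Reactants: 14 the heptabenzyl bis-PMB ether
Product: 15 1,3,5-tris(benzyloxy)-2,4-bis[2,4-bis(benzyloxy)-6-hydroxyphenyl]benzene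
Conditions: TFA (5% v/v), 1,3,5-trimethoxybenzene (20 equiv), CH2Cl2, 0 °C
Reagents that add atoms: none
Why: Acid-induced SN1 cleavage ionises only the ether that gives the stabilised 4-methoxybenzyl cation, aryl benzyl ethers being inert to dilute TFA, and a large excess of an unhindered trialkoxyarene takes up the cation by Friedel–Crafts alkylation before the crowded C–H sites of the terphenyl can.

**Step 11**
Reactants: 15 the diol
Product: 17 disodium salt of the hepta-O-benzyl bis(sulfate), via bis(pyridinium) bis(sulfate) 16 (not isolated)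
Conditions: SO3·pyridine (10 equiv), pyridine, 50 °C; then aq NaHCO3 to pH 8
Reagents that add atoms: sulfur trioxide pyridine complex, O=S(=O)([O-])[n+]1ccccc1; sodium hydrogencarbonate, [Na+].OC([O-])=O
Why: O-sulfonation of phenols with an amine–SO3 complex is standard, only the two freed O-2 hydroxyls can react, and exchange to the sodium salt gives a base-stable form that can be purified.

**Step 12**
Reactants: 17 disodium salt of the hepta-O-benzyl bis(sulfate)
Product: 19 2,4-bis[2,4-dihydroxy-6-(sulfooxy)phenyl]benzene-1,3,5-triol (target), via disodium salt of the target 18 (not isolated)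
Conditions: H2 (1 atm), 10% Pd/C, THF–MeOH–H2O, rt, Ar handling; filter; 0.1 M HCl (2.0 equiv), 0 °C, C18 desalting, freeze-drying
Reagents that add atoms: none
Why: Catalytic hydrogenolysis cleaves all seven aryl benzyl ethers in neutral medium, to which aryl sulfate salts are inert, and a brief cold protonation gives the acid form as drawn while keeping acid-catalysed S–O hydrolysis slow.

**Compound list**

1 | phloroglucinol | Oc1cc(O)cc(O)c1 | starting material
2 | 1,3,5-triacetoxybenzene | CC(=O)Oc1cc(OC(C)=O)cc(OC(C)=O)c1 | intermediate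
3 | benzyl chloride | ClCc1ccccc1 | starting material
4 | 1,3,5-tris(benzyloxy)benzene | c1ccc(COc2cc(OCc3ccccc3)cc(OCc3ccccc3)c2)cc1 | intermediate
5 | 4-hydroxy-6-methyl-2H-pyran-2-one | Cc1cc(O)cc(=O)o1 | starting material
6 | 3-diazo-6-methyl-2H-pyran-2,4(3H)-dione | CC1=CC(=O)C(=[N+]=[N-])C(=O)O1 | intermediate
7 | 4-hydroxy-6-methyl-3-[2,4,6-tris(benzyloxy)phenyl]-2H-pyran-2-one | Cc1cc(O)c(-c2c(OCc3ccccc3)cc(OCc3ccccc3)cc2OCc2ccccc2)c(=O)o1 | intermediate
8 | 4-methoxybenzyl chloride | COc1ccc(CCl)cc1 | starting material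
9 | 4-[(4-methoxybenzyl)oxy]-6-methyl-3-[2,4,6-tris(benzyloxy)phenyl]-2H-pyran-2-one | Cc1cc(OCc2ccc(OC)cc2)c(-c2c(OCc3ccccc3)cc(OCc3ccccc3)cc2OCc2ccccc2)c(=O)o1 | intermediate
10 | 1,3,5-tris(benzyloxy)-2-(4-hydroxy-6-methyl-2-oxo-2H-pyran-3-yl)-4-{4-[(4-methoxybenzyl)oxy]-6-methyl-2-oxo-2H-pyran-3-yl}benzene | Cc1cc(OCc2ccc(OC)cc2)c(-c2c(OCc3ccccc3)cc(OCc3ccccc3)c(-c3c(O)cc(C)oc3=O)c2OCc2ccccc2)c(=O)o1 | intermediate
11 | 1,3,5-tris(benzyloxy)-2,4-bis{4-[(4-methoxybenzyl)oxy]-6-methyl-2-oxo-2H-pyran-3-yl}benzene | Cc1cc(OCc2ccc(OC)cc2)c(-c2c(OCc3ccccc3)cc(OCc3ccccc3)c(-c3c(OCc4ccc(OC)cc4)cc(C)oc3=O)c2OCc2ccccc2)c(=O)o1 | intermediate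
12 | bis(4-methoxybenzyl) 2,2'-[2,4,6-tris(benzyloxy)-1,3-phenylene]bis{(2E)-3-[(4-methoxybenzyl)oxy]-5-oxohex-2-enoate}, ester and acetonyl cis on each double bond | CC(=O)C/C(OCc1ccc(OC)cc1)=C(C(=O)OCc1ccc(OC)cc1)/c1c(OCc2ccccc2)cc(OCc2ccccc2)c(/C(C(=O)OCc2ccc(OC)cc2)=C(OCc2ccc(OC)cc2)/CC(C)=O)c1OCc1ccccc1 | intermediate
13 | 1,3,5-tris(benzyloxy)-2,4-bis{2,4-dihydroxy-6-[(4-methoxybenzyl)oxy]phenyl}benzene | COc1ccc(COc2cc(O)cc(O)c2-c2c(OCc3ccccc3)cc(OCc3ccccc3)c(-c3c(O)cc(O)cc3OCc3ccc(OC)cc3)c2OCc2ccccc2)cc1 | intermediate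
14 | 1,3,5-tris(benzyloxy)-2,4-bis{2,4-bis(benzyloxy)-6-[(4-methoxybenzyl)oxy]phenyl}benzene | COc1ccc(COc2cc(OCc3ccccc3)cc(OCc3ccccc3)c2-c2c(OCc3ccccc3)cc(OCc3ccccc3)c(-c3c(OCc4ccccc4)cc(OCc4ccccc4)cc3OCc3ccc(OC)cc3)c2OCc2ccccc2)cc1 | intermediate
15 | 1,3,5-tris(benzyloxy)-2,4-bis[2,4-bis(benzyloxy)-6-hydroxyphenyl]benzene | Oc1cc(OCc2ccccc2)cc(OCc2ccccc2)c1-c1c(OCc2ccccc2)cc(OCc2ccccc2)c(-c2c(O)cc(OCc3ccccc3)cc2OCc2ccccc2)c1OCc1ccccc1 | intermediate
16 | bis(pyridinium) salt of the hepta-O-benzyl bis(sulfate) | c1cc[nH+]cc1.c1cc[nH+]cc1.[O-]S(=O)(=O)Oc1cc(OCc2ccccc2)cc(OCc2ccccc2)c1-c1c(OCc2ccccc2)cc(OCc2ccccc2)c(-c2c(OS(=O)(=O)[O-])cc(OCc3ccccc3)cc2OCc2ccccc2)c1OCc1ccccc1 | intermediate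
17 | disodium salt of the hepta-O-benzyl bis(sulfate) | [Na+].[Na+].[O-]S(=O)(=O)Oc1cc(OCc2ccccc2)cc(OCc2ccccc2)c1-c1c(OCc2ccccc2)cc(OCc2ccccc2)c(-c2c(OS(=O)(=O)[O-])cc(OCc3ccccc3)cc2OCc2ccccc2)c1OCc1ccccc1 | intermediate
18 | disodium salt of the target | [Na+].[Na+].[O-]S(=O)(=O)Oc1cc(O)cc(O)c1-c1c(O)cc(O)c(-c2c(O)cc(O)cc2OS(=O)(=O)[O-])c1O | intermediate
19 | 2,4-bis[2,4-dihydroxy-6-(sulfooxy)phenyl]benzene-1,3,5-triol | O=S(=O)(O)Oc1cc(O)cc(O)c1-c1c(O)cc(O)c(-c2c(O)cc(O)cc2OS(=O)(=O)O)c1O | target

**Step count**

Total steps: 12. Longest linear sequence: 11 (steps 1, 2 and 4–12 from phloroglucinol); step 3 is a one-step branch.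

**Steps most likely to fail**

Step 8. Several processes may interfere during the long heating:
- The reaction may stall after lactone opening, or after only one arm has closed.
- The tag may be lost from the vinylogous ester by SN2 attack of alkoxide.
- The acetyl end of the opened chain may be lost by retro-Claisen cleavage.
- The benzyl ethers may erode.

The fallback makes the nucleophilic carbon doubly activated, so that closure becomes a Dieckmann condensation of a beta-keto ester at 65 °C or below. It sets out from 11. The two 6-methyl groups are deprotonated with LiHMDS (5 equiv, THF, −78 °C) and C-acylated with bis(4-methoxybenzyl) carbonate F1 (made from 4-methoxybenzyl alcohol and 1,1'-carbonyldiimidazole), which would give the bis(pyranon-6-ylacetate) F2. Sodium 4-methoxybenzyl oxide in THF–4-methoxybenzyl alcohol at 25–65 °C then opens both lactones, and the beta-keto ester anions close onto the cis esters to give the terphenyl diester F3, which carries a CO2PMB group at C5 of rings A and C. Aqueous KOH at reflux followed by warm AcOH removes these carbons by saponification and decarboxylation of the 2,6-dihydroxybenzoic acid units. This comes back to the route at 13.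

Step 6. The carbenoid may be diverted into O–H insertion with the enol of the accumulating product, into the C5=C6 bond of the pyranone already in place, or into the anisyl ring. Attack at the crowded ring-B position may also be too slow. The fallback reverses the polarity of the bond formation (Pinhey arylation) and sets out from 9. Direct plumbation of the remaining activated ring-B position with Pb(OAc)4 in CHCl3 would give the aryllead triacetate F4. This tetravalent lead reagent arylates C3 of 5 by ligand coupling (pyridine, CHCl3, 40–60 °C), a process that tolerates two ortho substituents. This comes back to the route at 10.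

Step 10. The 4-methoxybenzyl cation may be transferred from oxygen to a carbon of the very electron-rich terphenyl rings, in the solvent cage or between molecules, faster than the scavenger intercepts it. The fallback deactivates the outer rings before the tag is ionised and sets out from 13. Ac2O in pyridine would give the tetraacetate F5, and TFA with 1,3,5-trimethoxybenzene then frees the diol tetraacetate F6. SO3·pyridine followed by NaHCO3 gives the disodium bis(sulfate) tetraacetate F7. NH3 in MeOH at 0 °C removes the acetates by aminolysis to give the tri-O-benzyl bis(sulfate) F8. Hydrogenolysis of the three ring-B benzyl ethers over Pd/C comes back to the route at 18.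

**Further compounds**

F1 | step 8 | bis(4-methoxybenzyl) carbonate | COc1ccc(COC(=O)OCc2ccc(OC)cc2)cc1
F2 | step 8 | bis(4-methoxybenzyl) 2,2'-{[2,4,6-tris(benzyloxy)-1,3-phenylene]bis[4-(4-methoxybenzyloxy)-2-oxo-2H-pyran-3,6-diyl]}diacetate | COc1ccc(COC(=O)Cc2cc(OCc3ccc(OC)cc3)c(-c3c(OCc4ccccc4)cc(OCc4ccccc4)c(-c4c(OCc5ccc(OC)cc5)cc(CC(=O)OCc5ccc(OC)cc5)oc4=O)c3OCc3ccccc3)c(=O)o2)cc1
F3 | step 8 | terphenyl 13 carrying a 4-methoxybenzyl carboxylate at C5 of ring A and of ring C | COc1ccc(COC(=O)c2c(O)cc(OCc3ccc(OC)cc3)c(-c3c(OCc4ccccc4)cc(OCc4ccccc4)c(-c4c(OCc5ccc(OC)cc5)cc(O)c(C(=O)OCc5ccc(OC)cc5)c4O)c3OCc3ccccc3)c2O)cc1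
F4 | step 6 | {2,4,6-tris(benzyloxy)-3-[4-(4-methoxybenzyloxy)-6-methyl-2-oxo-2H-pyran-3-yl]phenyl}lead triacetate | Cc1cc(OCc2ccc(OC)cc2)c(-c2c(OCc3ccccc3)cc(OCc3ccccc3)c([Pb](OC(C)=O)(OC(C)=O)OC(C)=O)c2OCc2ccccc2)c(=O)o1
F5 | step 10 | tetraacetate of 13 | COc1ccc(COc2cc(OC(C)=O)cc(OC(C)=O)c2-c2c(OCc3ccccc3)cc(OCc3ccccc3)c(-c3c(OC(C)=O)cc(OC(C)=O)cc3OCc3ccc(OC)cc3)c2OCc2ccccc2)cc1
F6 | step 10 | 1,3,5-tris(benzyloxy)-2,4-bis(2,4-diacetoxy-6-hydroxyphenyl)benzene | CC(=O)Oc1cc(O)c(-c2c(OCc3ccccc3)cc(OCc3ccccc3)c(-c3c(O)cc(OC(C)=O)cc3OC(C)=O)c2OCc2ccccc2)c(OC(C)=O)c1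
F7 | step 10 | disodium bis(sulfate) of F6 | [Na+].[Na+].CC(=O)Oc1cc(OS(=O)(=O)[O-])c(-c2c(OCc3ccccc3)cc(OCc3ccccc3)c(-c3c(OS(=O)(=O)[O-])cc(OC(C)=O)cc3OC(C)=O)c2OCc2ccccc2)c(OC(C)=O)c1
F8 | step 10 | disodium salt of the ring-B tri-O-benzyl ether of the target | [Na+].[Na+].[O-]S(=O)(=O)Oc1cc(O)cc(O)c1-c1c(OCc2ccccc2)cc(OCc2ccccc2)c(-c2c(O)cc(O)cc2OS(=O)(=O)[O-])c1OCc1ccccc1
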